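**Plan**

- Retrosynthesis: the two aryl O–CH2OMe acetal bonds are cut first. Then both bonds of the ring A carbonyl carbon, C1'–C(=O) and C(=O)–CH2, are cut, leaving a ring A bromide, carbon monoxide and the ring B methyl ketone. The C3'–CH2 bond of the prenyl group is cut last.
- Enabling feature: the carbonyl carbon on C1' of ring A (C2' OMe, C3' prenyl, C4' OH) is one carbon between an aryl carbon and an enolisable CH2, so it can come from CO. C2' carries OMe, not OH, so the diketone cannot close to a flavone.
- Forward: ring A is protected and prenylated at C3', between its two oxygens, with bromine already at C1'. Ring B is protected. The two halves and CO are joined on palladium as an open chain, with no ring formed, and both acetals are then removed.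
- Stereochemistry: none to set. The target is achiral and its only alkene carries two identical methyl groups.

Key step: step 4

Assumption: the target is treated as the diketo tautomer drawn, which equilibrates freely with its enol forms; CO is taken from a cylinder or generated ex situ in a two-chamber vessel.

**Route**

Step 1
Reactants: 1 4-bromo-3-methoxyphenol
Product: 2 1-bromo-2-methoxy-4-(methoxymethoxy)benzene
Conditions: MOMCl, K2CO3, acetone, 0 °C → rt
Reagents that add atoms: chloromethyl methyl ether (MOMCl), COCCl
Why: Williamson-type O-alkylation of the phenoxide with the reactive α-chloro ether should give the aryl MOM acetal, which serves later both as protecting group and as ortho-directing group.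

Step 2
Reactants: 2 1-bromo-2-methoxy-4-(methoxymethoxy)benzene; 3 prenyl bromide (1-bromo-3-methylbut-2-ene)
Product: 6 1-bromo-2-methoxy-4-(methoxymethoxy)-3-(3-methylbut-2-enyl)benzene, via aryllithium 4 (not isolated), via arylcopper 5 (not isolated)
Conditions: 2,2,6,6-tetramethylpiperidine, n-BuLi, THF, 0 °C; then 2, −78 °C; CuBr·SMe2 (1.2 equiv), −78 → −40 °C; then 3, −78 → 0 °C
Reagents that add atoms: none
Why: Directed ortho-metalation with a hindered lithium amide should remove the proton flanked by the OMe and OMOM groups without the bromine–lithium exchange an alkyllithium would cause, and after transmetalation to copper the aryl group should displace bromide from the primary carbon of prenyl bromide in a copper-mediated SN2 allylic substitution.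

Step 3
Reactants: 7 4'-hydroxyacetophenone
Product: 8 1-[4-(methoxymethoxy)phenyl]ethanone
Conditions: MOMCl, K2CO3, acetone, 0 °C → rt
Reagents that add atoms: chloromethyl methyl ether (MOMCl), COCCl
Why: Williamson-type O-alkylation of the acidic para-acyl phenol should proceed under carbonate conditions that do not enolise the methyl ketone.

Step 4
Reactants: 6 1-bromo-2-methoxy-4-(methoxymethoxy)-3-(3-methylbut-2-enyl)benzene; 8 1-[4-(methoxymethoxy)phenyl]ethanone; 9 carbon monoxide
Product: 12 1-[2-methoxy-4-(methoxymethoxy)-3-(3-methylbut-2-enyl)phenyl]-3-[4-(methoxymethoxy)phenyl]propane-1,3-dione, via sodium enolate 10 (not isolated), via sodium diketonate 11 (not isolated)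
Conditions: 8 (2.2 equiv), NaN(SiMe3)2 (2.1 equiv), THF, 0 °C; then 6, CO (2 bar), Pd(dba)2 (5 mol %), 1,3-bis(diphenylphosphino)propane (DPPP, 5 mol %), THF, 80 °C, sealed vessel; then AcOH
Reagents that add atoms: none
Why: Zerovalent palladium should insert into the C1'–Br bond of 6, CO should coordinate and migrate to give an aroylpalladium bromide of divalent palladium held by the chelating bisphosphine, and the sodium enolate 10 should then replace bromide and undergo C–C reductive elimination, so that the C1'–C(=O) and C(=O)–CH2 bonds both form in one catalytic cycle. The closest known reaction type is the palladium-catalysed carbonylative α-arylation of ketone enolates with aryl bromides to give 1,3-diketones. No ring is closed, since the chain stays open between rings A and B, and no stereocentre is formed. The step needs carbonylation to win over direct α-arylation and C-acylation to win over O-acylation: the CO atmosphere and the cis-chelating ligand should make migratory insertion at arylpalladium faster than enolate transfer, and the second equivalent of 10 should remove the product at once as the chelated sodium diketonate 11, which also blocks a second acylation. In the substrate, bromine sits exactly at C1' with only a methoxy group as ortho neighbour, the MOM acetals are inert to the enolate base, and the trisubstituted prenyl alkene, meta to the palladium-bearing carbon, can neither chelate nor insert readily.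

Step 5
Reactants: 12 1-[2-methoxy-4-(methoxymethoxy)-3-(3-methylbut-2-enyl)phenyl]-3-[4-(methoxymethoxy)phenyl]propane-1,3-dione
Product: 13 1-[4-hydroxy-2-methoxy-3-(3-methylbut-2-enyl)phenyl]-3-(4-hydroxyphenyl)propane-1,3-dione
Conditions: HCl (1 M in MeOH), MeOH/THF, 0 °C → rt
Reagents that add atoms: none
Why: Acid-catalysed acetal solvolysis (MOM ether cleavage) in methanol should free both phenols with loss of dimethoxymethane, the C2' methyl ether ruling out cyclodehydration of the diketone and the low temperature sparing the prenyl alkene.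

**Compound list**

1 | 4-bromo-3-methoxyphenol | COc1cc(O)ccc1Br | starting material
2 | 1-bromo-2-methoxy-4-(methoxymethoxy)benzene | COCOc1ccc(Br)c(OC)c1 | intermediate
3 | prenyl bromide (1-bromo-3-methylbut-2-ene) | CC(C)=CCBr | starting material
4 | [3-bromo-2-methoxy-6-(methoxymethoxy)phenyl]lithium | [Li]c1c(OC)c(Br)ccc1OCOC | intermediate
5 | [3-bromo-2-methoxy-6-(methoxymethoxy)phenyl]copper | [Cu]c1c(OC)c(Br)ccc1OCOC | intermediate
6 | 1-bromo-2-methoxy-4-(methoxymethoxy)-3-(3-methylbut-2-enyl)benzene | COCOc1ccc(Br)c(OC)c1CC=C(C)C | intermediate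
7 | 4'-hydroxyacetophenone | CC(=O)c1ccc(O)cc1 | starting material
8 | 1-[4-(methoxymethoxy)phenyl]ethanone | CC(=O)c1ccc(OCOC)cc1 | intermediate
9 | carbon monoxide | [C-]#[O+] | starting material
10 | sodium 1-[4-(methoxymethoxy)phenyl]ethenolate | C=C([O-])c1ccc(OCOC)cc1.[Na+] | intermediate
11 | sodium 3-[2-methoxy-4-(methoxymethoxy)-3-(3-methylbut-2-enyl)phenyl]-1-[4-(methoxymethoxy)phenyl]-3-oxoprop-1-en-1-olate | COCOc1ccc(C(=O)C=C([O-])c2ccc(OCOC)cc2)c(OC)c1CC=C(C)C.[Na+] | intermediate
12 | 1-[2-methoxy-4-(methoxymethoxy)-3-(3-methylbut-2-enyl)phenyl]-3-[4-(methoxymethoxy)phenyl]propane-1,3-dione | COCOc1ccc(C(=O)CC(=O)c2ccc(OCOC)cc2)c(OC)c1CC=C(C)C | intermediate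
13 | 1-[4-hydroxy-2-methoxy-3-(3-methylbut-2-enyl)phenyl]-3-(4-hydroxyphenyl)propane-1,3-dione | COc1c(C(=O)CC(=O)c2ccc(O)cc2)ccc(O)c1CC=C(C)C | target

**Count and risks**

Total step count: 5. Longest linear sequence: 4 steps (steps 1, 2, 4 and 5); the ring B branch (step 3) joins at step 4.

Steps most likely to fail:

1. Step 2. The metalation may be incomplete, or the base may deprotonate next to bromine, after which LiBr is lost or bromine migrates around the ring. The copper step may also deliver the allyl group at its tertiary end. The fallback sets out from 2 and comes back at 6, and it takes the halogen out of the ring while the carbanion chemistry is done.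
   - Compound 2 would undergo bromine–lithium exchange with n-BuLi (THF, −78 °C) to give [2-methoxy-4-(methoxymethoxy)phenyl]lithium F1.
   - Trapping with Me3SiCl would give [2-methoxy-4-(methoxymethoxy)phenyl]trimethylsilane F2.
   - This halogen-free arene would be lithiated between its two oxygens with n-BuLi/TMEDA (THF, 0 °C) to give [2-methoxy-6-(methoxymethoxy)-3-(trimethylsilyl)phenyl]lithium F3.
   - Prenylation with 3 and catalytic CuI would give [2-methoxy-4-(methoxymethoxy)-3-(3-methylbut-2-enyl)phenyl]trimethylsilane F4.
   - Ipso-bromodesilylation with NBS in dry MeCN at −20 °C should return bromine to the carbon that carried silicon and give 6. Ipso attack para to the acetal oxygen is expected to be faster than attack on the side-chain alkene.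

2. Step 4. Oxidative addition of the electron-rich, ortho-substituted bromide may be slow under CO. The enolate may also couple without CO uptake, or the aroylpalladium intermediate may be intercepted by nitrogen species from the base. The fallback sets out from 6 and comes back at 12 through 11, and it replaces the catalytic carbonylation by a crossed Claisen condensation.
   - Compound 6 would undergo bromine–lithium exchange with n-BuLi (THF, −78 °C) to give [2-methoxy-4-(methoxymethoxy)-3-(3-methylbut-2-enyl)phenyl]lithium F5.
   - Adding F5 to an excess of ClCO2Me would give methyl 2-methoxy-4-(methoxymethoxy)-3-(3-methylbut-2-enyl)benzoate F6.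
   - F6 would be condensed with two equivalents of the sodium enolate 10 (from 8 and NaN(SiMe3)2) in THF, 0 °C → reflux, to give the diketonate 11 and, after AcOH, 12.

3. Step 5. The acid may add the freed C4' hydroxyl, HCl or methanol across the prenyl double bond (closure to a dimethylchroman), or the acetal cleavage may stall. The fallback sets out from 1 and 7 and comes back at 13, and it changes the protecting group to one cleaved by fluoride. Both phenols would be carried as 2-(trimethylsilyl)ethoxymethyl (SEM) ethers, which direct the lithiation as MOM does.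
   - Compound 1 with SEMCl and K2CO3 in DMF would give 1-bromo-2-methoxy-4-{[2-(trimethylsilyl)ethoxy]methoxy}benzene F7.
   - Lithium 2,2,6,6-tetramethylpiperidide would convert F7 into [3-bromo-2-methoxy-6-{[2-(trimethylsilyl)ethoxy]methoxy}phenyl]lithium F8.
   - CuBr·SMe2 would convert F8 into [3-bromo-2-methoxy-6-{[2-(trimethylsilyl)ethoxy]methoxy}phenyl]copper F9.
   - Prenyl bromide 3 would then give 1-bromo-2-methoxy-3-(3-methylbut-2-enyl)-4-{[2-(trimethylsilyl)ethoxy]methoxy}benzene F10.
   - Compound 7 with SEMCl and K2CO3 would give 1-(4-{[2-(trimethylsilyl)ethoxy]methoxy}phenyl)ethanone F11.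
   - NaN(SiMe3)2 would convert F11 into sodium 1-(4-{[2-(trimethylsilyl)ethoxy]methoxy}phenyl)ethenolate F12.
   - Carbonylative coupling of F10, 9 and F12 under the conditions of step 4 would give the sodium diketonate of the bis-SEM diketone F13.
   - AcOH would give 1-[2-methoxy-3-(3-methylbut-2-enyl)-4-{[2-(trimethylsilyl)ethoxy]methoxy}phenyl]-3-(4-{[2-(trimethylsilyl)ethoxy]methoxy}phenyl)propane-1,3-dione F14.
   - Bu4NF in THF/DMPU at 60 °C should then fragment both SEM groups without any acid and give 13.

**Further compounds**

F1 | step 2 | [2-methoxy-4-(methoxymethoxy)phenyl]lithium | [Li]c1ccc(OCOC)cc1OC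
F2 | step 2 | [2-methoxy-4-(methoxymethoxy)phenyl]trimethylsilane | C[Si](C)(C)c1ccc(OCOC)cc1OC
F3 | step 2 | [2-methoxy-6-(methoxymethoxy)-3-(trimethylsilyl)phenyl]lithium | C[Si](C)(C)c1ccc(OCOC)c([Li])c1OC
F4 | step 2 | [2-methoxy-4-(methoxymethoxy)-3-(3-methylbut-2-enyl)phenyl]trimethylsilane | C[Si](C)(C)c1ccc(OCOC)c(CC=C(C)C)c1OC
F5 | step 4 | [2-methoxy-4-(methoxymethoxy)-3-(3-methylbut-2-enyl)phenyl]lithium | [Li]c1ccc(OCOC)c(CC=C(C)C)c1OC
F6 | step 4 | methyl 2-methoxy-4-(methoxymethoxy)-3-(3-methylbut-2-enyl)benzoate | COC(=O)c1ccc(OCOC)c(CC=C(C)C)c1OC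
F7 | step 5 | 1-bromo-2-methoxy-4-{[2-(trimethylsilyl)ethoxy]methoxy}benzene | COc1cc(OCOCC[Si](C)(C)C)ccc1Br
F8 | step 5 | [3-bromo-2-methoxy-6-{[2-(trimethylsilyl)ethoxy]methoxy}phenyl]lithium | [Li]c1c(OC)c(Br)ccc1OCOCC[Si](C)(C)C
F9 | step 5 | [3-bromo-2-methoxy-6-{[2-(trimethylsilyl)ethoxy]methoxy}phenyl]copper | [Cu]c1c(OC)c(Br)ccc1OCOCC[Si](C)(C)C
F10 | step 5 | 1-bromo-2-methoxy-3-(3-methylbut-2-enyl)-4-{[2-(trimethylsilyl)ethoxy]methoxy}benzene | COc1c(Br)ccc(OCOCC[Si](C)(C)C)c1CC=C(C)C
F11 | step 5 | 1-(4-{[2-(trimethylsilyl)ethoxy]methoxy}phenyl)ethanone | CC(=O)c1ccc(OCOCC[Si](C)(C)C)cc1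
F12 | step 5 | sodium 1-(4-{[2-(trimethylsilyl)ethoxy]methoxy}phenyl)ethenolate | C=C([O-])c1ccc(OCOCC[Si](C)(C)C)cc1.[Na+]
F13 | step 5 | sodium 3-[2-methoxy-3-(3-methylbut-2-enyl)-4-{[2-(trimethylsilyl)ethoxy]methoxy}phenyl]-3-oxo-1-(4-{[2-(trimethylsilyl)ethoxy]methoxy}phenyl)prop-1-en-1-olate | COc1c(C(=O)C=C([O-])c2ccc(OCOCC[Si](C)(C)C)cc2)ccc(OCOCC[Si](C)(C)C)c1CC=C(C)C.[Na+]
F14 | step 5 | 1-[2-methoxy-3-(3-methylbut-2-enyl)-4-{[2-(trimethylsilyl)ethoxy]methoxy}phenyl]-3-(4-{[2-(trimethylsilyl)ethoxy]methoxy}phenyl)propane-1,3-dione | COc1c(C(=O)CC(=O)c2ccc(OCOCC[Si](C)(C)C)cc2)ccc(OCOCC[Si](C)(C)C)c1CC=C(C)C
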